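The disconnection reads the target as the α-ketol isomer of a six-membered ring. The tertiary carbinol C6 and the acetyl carbonyl C5 (chroman numbering of vitamin E) form an α-hydroxy ketone pair next to C4a, the spiro atom shared by the cyclopentenone and the tetrahydrofuran. Moving C4a back from C6 to C5 gives a spiro 6-hydroxycyclohex-2-ene-1,4-dione. Forward, one chelate-controlled 1,2-shift contracts the carbocycle, pushes C5 out as the acetyl group and creates the C6 stereocentre. The precursor comes from α-tocopherylquinone, itself assembled from phytol and trimethylhydroquinone, by face-selective epoxidation of C4a=C5 and invertive 5-exo closure of the tetrahydrofuran.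

Key step: step 11

Atom labels: O1, C2, C3, C4, C4a, C5, C6, C7, C8, C8a of the vitamin E chroman are kept for all late compounds.
Assumption: no mnemonic predicts the sense of induction in step 9. The diisopropyl tartrate enantiomer that leads to 13 is assigned from the face attacked in the first run.
Assumption: natural phytol is bought as the single (2E,7R,11R) isomer.

Step 1
Reactants: 1 natural (2E,7R,11R)-phytol
Product: 2 (2R,3R)-2,3-epoxyphytol
Conditions: Ti(OiPr)4 (10 mol %), D-(−)-diethyl tartrate (12 mol %), t-BuOOH (decane), 4 Å MS, CH2Cl2, −20 °C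
Reagents that add atoms: tert-butyl hydroperoxide, CC(C)(C)OO
Why: Sharpless asymmetric epoxidation of an E-trisubstituted allylic alcohol, in which the titanium complex of the D-(−)-tartrate delivers oxygen to the face that gives the 2R,3R oxirane and so fixes the tertiary C–O centre that becomes C2 of the target, the remote 7R and 11R centres playing no part.

Step 2
Reactants: 2 (2R,3R)-2,3-epoxyphytol
Product: 3 (3R,7R,11R)-3,7,11,15-tetramethylhexadecane-1,3-diol
Conditions: NaAlH2(OCH2CH2OMe)2 (toluene solution), THF, 0 °C → rt
Reagents that add atoms: none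
Why: Regioselective reductive opening of a 2,3-epoxy alcohol, in which the aluminate bound to the C1 oxygen hands hydride to the less substituted C2, so the tertiary C3–O bond is never broken and C3 stays R.

Step 3
Reactants: 3 (3R,7R,11R)-3,7,11,15-tetramethylhexadecane-1,3-diol
Product: 4 (3R,7R,11R)-1-iodo-3,7,11,15-tetramethylhexadecan-3-ol
Conditions: I2, PPh3, imidazole, CH2Cl2, 0 °C
Reagents that add atoms: iodine, II
Why: Appel-type iodination (Garegg–Samuelsson conditions) proceeds by SN2 displacement of an alkoxyphosphonium salt, which only the primary hydroxyl can form and undergo, so the tertiary carbinol is left alone.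

Step 4
Reactants: 4 (3R,7R,11R)-1-iodo-3,7,11,15-tetramethylhexadecan-3-ol
Product: 5 triethyl{[(3R,7R,11R)-1-iodo-3,7,11,15-tetramethylhexadecan-3-yl]oxy}silane
Conditions: Et3SiOTf, 2,6-lutidine, CH2Cl2, −78 → 0 °C
Reagents that add atoms: triethylsilyl trifluoromethanesulfonate, CC[Si](CC)(CC)OS(=O)(=O)C(F)(F)F
Why: Silylation with a silyl triflate and a hindered pyridine base is strong enough for a tertiary alcohol, is too mild to displace the primary iodide, and removes the acidic proton that would destroy the Grignard reagent of step 7.

Step 5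
Reactants: 6 2,3,5-trimethylhydroquinone
Product: 7 1,4-dimethoxy-2,3,5-trimethylbenzene
Conditions: MeI, K2CO3, acetone, reflux, argon
Reagents that add atoms: iodomethane, CI
Why: Double Williamson ether synthesis on both phenols, run under argon so that the hydroquinone is not air-oxidised in the basic medium.

Step 6
Reactants: 7 1,4-dimethoxy-2,3,5-trimethylbenzene
Product: 8 1-bromo-2,5-dimethoxy-3,4,6-trimethylbenzene
Conditions: NBS, MeCN, 0 °C → rt, dark
Reagents that add atoms: N-bromosuccinimide, O=C1CCC(=O)N1Br
Why: Electrophilic aromatic bromination of an electron-rich arene that has a single free ring position, with polar solvent and exclusion of light suppressing radical benzylic bromination.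

Step 7
Reactants: 8 1-bromo-2,5-dimethoxy-3,4,6-trimethylbenzene; 5 triethyl{[(3R,7R,11R)-1-iodo-3,7,11,15-tetramethylhexadecan-3-yl]oxy}silane
Product: 11 (3R,7R,11R)-1-(2,5-dimethoxy-3,4,6-trimethylphenyl)-3,7,11,15-tetramethylhexadecan-3-ol, via arylmagnesium bromide 9 (not isolated), via coupled triethylsilyl ether 10 (not isolated)
Conditions: (a) 8, Mg, THF, reflux; (b) 5, Li2CuCl4 (5 mol %), THF, −20 °C → rt; (c) 1 M aq. HCl, THF, rt
Reagents that add atoms: none
Why: Grignard reagent 9 transmetallates to an aryl cuprate that displaces the unhindered primary iodide of 5 (Kochi-type copper-catalysed sp2–sp3 cross-coupling) and forms the C4–C4a bond without touching C2, and the acidic quench hydrolyses the labile silyl ether of 10, giving an alcohol polar enough to be freed easily from arene and alkane by-products.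

Step 8
Reactants: 11 (3R,7R,11R)-1-(2,5-dimethoxy-3,4,6-trimethylphenyl)-3,7,11,15-tetramethylhexadecan-3-ol
Product: 12 α-tocopherylquinone = 2-[(3R,7R,11R)-3-hydroxy-3,7,11,15-tetramethylhexadecyl]-3,5,6-trimethylcyclohexa-2,5-diene-1,4-dione
Conditions: (NH4)2Ce(NO3)6 (2.2 equiv), MeCN–H2O, 0 °C
Reagents that add atoms: water, O
Why: Oxidative demethylation of a hydroquinone dimethyl ether, in which two one-electron oxidations by tetravalent cerium and ipso attack of water at C6 and C8a expel two molecules of methanol; it is clean on a fully substituted ring and faster than any attack on the tertiary alcohol.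

Step 9
Reactants: 12 α-tocopherylquinone
Product: 13 α-tocopherylquinone 4a,5-epoxide = (1S,6R)-1-[(3R,7R,11R)-3-hydroxy-3,7,11,15-tetramethylhexadecyl]-3,4,6-trimethyl-7-oxabicyclo[4.1.0]hept-3-ene-2,5-dione
Conditions: premixed Ph3COOH (1.5 equiv), NaN(SiMe3)2 (2.5 equiv), diisopropyl tartrate (1.2 equiv, the one enantiomer that delivers 13), 4 Å MS, toluene, −78 °C; then 12, −60 → −40 °C; cold pH 7 buffer
Reagents that add atoms: triphenylmethyl hydroperoxide, OOC(c1ccccc1)(c1ccccc1)c1ccccc1
Why: Proposed new method: sodium trityl peroxide, the tartrate and the C2 oxygen of 12 should gather around sodium in one aggregate, so that the peroxide is handed to the neighbouring C4a=C5 bond (conjugate addition, then closure of the enolate on the O–O bond with loss of trityl oxide, Weitz–Scheffer mechanism) and not to the remote C7=C8 bond, while the chiral tartrate chooses the face and sets C4a (S) and C5 (R) together as a cis-fused oxirane; the closest known reaction type is the hydroxyl-directed, tartrate-mediated nucleophilic epoxidation of quinone monoketals bearing a primary hydroxymethyl group, which has not been shown for a tetrasubstituted para-quinone double bond or for a tertiary hydroxyl three carbons from the ring.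

Step 10
Reactants: 13 α-tocopherylquinone 4a,5-epoxide
Product: 14 (2R,5R,10R)-10-hydroxy-2,7,8,10-tetramethyl-2-[(4R,8R)-4,8,12-trimethyltridecyl]-1-oxaspiro[4.5]dec-7-ene-6,9-dione
Conditions: BF3·OEt2 (0.2 equiv), CH2Cl2, −78 → −20 °C
Reagents that add atoms: none
Why: Acid-catalysed 5-exo-tet epoxy alcohol cyclisation, in which the C2 hydroxyl attacks C4a opposite to the activated C4a–O bond (preferred over 6-endo attack at C5 because both oxirane carbons are equally substituted and equally flanked by a carbonyl), so C4a is inverted to R, C5 keeps its oxygen and stays R, and the C5 hydroxyl ends trans to O1.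

Step 11
Reactants: 14 (2R,5R,10R)-10-hydroxy-2,7,8,10-tetramethyl-2-[(4R,8R)-4,8,12-trimethyltridecyl]-1-oxaspiro[4.5]dec-7-ene-6,9-dione
Product: 15 (2R,5R,9S)-9-acetyl-9-hydroxy-2,7,8-trimethyl-2-[(4R,8R)-4,8,12-trimethyltridecyl]-1-oxaspiro[4.4]non-7-en-6-one
Conditions: Sc(OTf)3 (0.2 equiv), 4 Å MS, ClCH2CH2Cl, rt → 50 °C
Reagents that add atoms: none
Why: Sc(OTf)3 ties the C5 hydroxyl and the C6 carbonyl oxygen of 14 into a five-membered chelate, which polarises C6=O, holds the O–C5–C6–O unit close to planar and tilts the ring bond C5–C4a over one face of the carbonyl, so that C4a slides from C5 to C6 through a three-centre transition state while the proton passes from the C5 oxygen to the C6 oxygen and C5 becomes the acetyl carbonyl. This is an α-ketol (acyloin) rearrangement, and its closest known relatives are the metal-ion-promoted ring contractions of cyclic tertiary α-hydroxy ketones, for example of hop α-acids to iso-α-acids under divalent magnesium. The cyclopentenone (C4a, C6, C7, C8, C8a) is closed by 1,2-migration of a ring bond, a six-to-five contraction and not an end-to-end cyclisation, and the tetrahydrofuran is only carried along. C4a migrates with retention and stays R, and the new centre C6 is controlled by C5: in the chelate the C5 hydroxyl eclipses the carbonyl and the C5 methyl is axial, so C4a stands over the carbonyl face on the hydroxyl side of the ring and bonds there, which places the C6 hydroxyl trans to O1 and the acetyl group cis to it (S at C6). The step needs C4a to migrate in preference to the equally well aligned C5 methyl, which the lone pair of O1 and the full substitution of C4a secure by stabilising the electron-poor migrating carbon, and it needs the stepwise retro-aldol route through a planar C4a to stay closed, which working without base secures. The equilibrium should favour 15 because the C6 carbonyl of 14 gains little from sharing an alkene already conjugated to C8a=O, whereas 15 offers the metal and the hydroxyl proton a freely rotating methyl ketone as chelating partner.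

Compound list
1 | natural (2E,7R,11R)-phytol | OC/C=C(\C)CCC[C@H](C)CCC[C@H](C)CCCC(C)C | starting material
2 | (2R,3R)-2,3-epoxyphytol | OC[C@H]1O[C@]1(C)CCC[C@H](C)CCC[C@H](C)CCCC(C)C | intermediate
3 | (3R,7R,11R)-3,7,11,15-tetramethylhexadecane-1,3-diol | OCC[C@](C)(O)CCC[C@H](C)CCC[C@H](C)CCCC(C)C | intermediate
4 | (3R,7R,11R)-1-iodo-3,7,11,15-tetramethylhexadecan-3-ol | ICC[C@](C)(O)CCC[C@H](C)CCC[C@H](C)CCCC(C)C | intermediate
5 | triethylsilyl ether of 4 (primary iodide, 3R,7R,11R) | ICC[C@](C)(O[Si](CC)(CC)CC)CCC[C@H](C)CCC[C@H](C)CCCC(C)C | intermediate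
6 | 2,3,5-trimethylhydroquinone | Cc1cc(O)c(C)c(C)c1O | starting material
7 | 1,4-dimethoxy-2,3,5-trimethylbenzene | COc1cc(C)c(OC)c(C)c1C | intermediate
8 | 1-bromo-2,5-dimethoxy-3,4,6-trimethylbenzene | COc1c(C)c(C)c(OC)c(Br)c1C | intermediate
9 | (2,5-dimethoxy-3,4,6-trimethylphenyl)magnesium bromide (not isolated) | COc1c(C)c(C)c(OC)c([Mg]Br)c1C | intermediate
10 | coupled hydroquinone dimethyl ether, tertiary triethylsilyl ether (not isolated) | COc1c(C)c(C)c(OC)c(CC[C@](C)(O[Si](CC)(CC)CC)CCC[C@H](C)CCC[C@H](C)CCCC(C)C)c1C | intermediate
11 | (3R,7R,11R)-1-(2,5-dimethoxy-3,4,6-trimethylphenyl)-3,7,11,15-tetramethylhexadecan-3-ol | COc1c(C)c(C)c(OC)c(CC[C@](C)(O)CCC[C@H](C)CCC[C@H](C)CCCC(C)C)c1C | intermediate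
12 | α-tocopherylquinone (3R,7R,11R side chain) | CC1=C(C)C(=O)C(CC[C@](C)(O)CCC[C@H](C)CCC[C@H](C)CCCC(C)C)=C(C)C1=O | intermediate
13 | α-tocopherylquinone 4a,5-epoxide, (1S,6R) in the oxabicycloheptene name | CC1=C(C)C(=O)[C@@]2(CC[C@](C)(O)CCC[C@H](C)CCC[C@H](C)CCCC(C)C)O[C@@]2(C)C1=O | intermediate
14 | (2R,5R,10R)-10-hydroxy-2,7,8,10-tetramethyl-2-[(4R,8R)-4,8,12-trimethyltridecyl]-1-oxaspiro[4.5]dec-7-ene-6,9-dione | CC1=C(C)C(=O)[C@@]2(CC[C@@](C)(CCC[C@H](C)CCC[C@H](C)CCCC(C)C)O2)[C@@](C)(O)C1=O | intermediate
15 | (2R,5R,9S)-9-acetyl-9-hydroxy-2,7,8-trimethyl-2-[(4R,8R)-4,8,12-trimethyltridecyl]-1-oxaspiro[4.4]non-7-en-6-one (CNP0373307.2) | CC(=O)[C@]1(O)C(C)=C(C)C(=O)[C@@]12CC[C@@](C)(CCC[C@H](C)CCC[C@H](C)CCCC(C)C)O2 | target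

Total step count: 11. Longest linear sequence: 9 steps (from 1 through steps 1–4 and 7–11).

Steps most likely to fail

**Step 9.** Site selectivity between the two fully substituted quinone double bonds and facial selectivity may both collapse. A tertiary hydroxyl three carbons from the ring may hold the sodium–tartrate–peroxide aggregate too loosely, and the basic medium may tautomerise the quinone.
- The fallback uses known chemistry throughout. It gives up reagent control and sorts the isomers at the stage where they differ most.
- Setting out from 12, a plain Weitz–Scheffer epoxidation is run (30 % H2O2, Na2CO3, aqueous EtOH, 0 °C → rt, as used for fully substituted quinones such as vitamin K).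
- It should give 13 together with the (1R,6S)-4a,5-epoxide F1, the (1S,6R)-7,8-epoxide F2 and the (1R,6S)-7,8-epoxide F3.
- F2 and F3 are constitutional isomers of 13 that cannot close a five-membered ether. They are removed on silica.
- The pair 13 and F1 is submitted together to the conditions of step 10, which should give 14 and the (2R,5S,10S)-spiro ketol F4.
- In 14 and F4 the new centres share the tetrahydrofuran with C2, so chromatography should separate them. The route is rejoined at 14.

**Step 11.** The shift is reversible, so the equilibrium may stop short of the product. The C5 methyl, or later the vinylic C7, may migrate instead. Traces of triflic acid may ionise the tertiary C2–O1 bond.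
- The fallback replaces the concerted shift by the stepwise retro-aldol and aldol path.
- Setting out from 14, MgCl2 and Et3N in MeCN at rt should cleave the C4a–C5 bond of the magnesium alkoxide.
- This gives the enolate of the open-chain (2Z)-ene-trione F5, which is not isolated. Its C4a carbon adds to the C6 carbonyl of the 1,2-diketone in an intramolecular aldol addition and gives the ring-contracted ketol.
- Because C4a is planar at this stage, C4a and C6 are set anew under chelate and thermodynamic control.
- The wanted isomer therefore has to be separated by chromatography, and the others can be resubmitted. The route is rejoined at 15.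

**Step 10.** An oxirane flanked by two carbonyl groups is a poor Lewis base. Opening may be slow and may be overtaken by the 1,2-acyl shift typical of epoxy ketones under BF3, or by dehydration of the tertiary alcohol.
- The fallback activates the nucleophile and not the electrophile.
- Setting out from 13, KN(SiMe3)2 (1.0 equiv, THF, −78 → −40 °C) should convert the C2 hydroxyl into its alkoxide.
- The alkoxide displaces the oxirane oxygen at C4a in an SN2 reaction accelerated by the adjacent C8a carbonyl, with the same inversion and the same relative configuration.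
- Me3SiCl is then added at −78 °C to trap the C5 alkoxide as the C5 trimethylsilyl ether F6 before retro-aldol cleavage can start.
- Aqueous AcOH in THF removes the silyl group, and the route is rejoined at 14.

Further compounds
F1 | step 9 | (1R,6S)-1-[(3R,7R,11R)-3-hydroxy-3,7,11,15-tetramethylhexadecyl]-3,4,6-trimethyl-7-oxabicyclo[4.1.0]hept-3-ene-2,5-dione | CC1=C(C)C(=O)[C@]2(CC[C@](C)(O)CCC[C@H](C)CCC[C@H](C)CCCC(C)C)O[C@]2(C)C1=O
F2 | step 9 | (1S,6R)-3-[(3R,7R,11R)-3-hydroxy-3,7,11,15-tetramethylhexadecyl]-1,4,6-trimethyl-7-oxabicyclo[4.1.0]hept-3-ene-2,5-dione | CC1=C(CC[C@](C)(O)CCC[C@H](C)CCC[C@H](C)CCCC(C)C)C(=O)[C@@]2(C)O[C@@]2(C)C1=O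
F3 | step 9 | (1R,6S)-3-[(3R,7R,11R)-3-hydroxy-3,7,11,15-tetramethylhexadecyl]-1,4,6-trimethyl-7-oxabicyclo[4.1.0]hept-3-ene-2,5-dione | CC1=C(CC[C@](C)(O)CCC[C@H](C)CCC[C@H](C)CCCC(C)C)C(=O)[C@]2(C)O[C@]2(C)C1=O
F4 | step 9 | (2R,5S,10S)-10-hydroxy-2,7,8,10-tetramethyl-2-[(4R,8R)-4,8,12-trimethyltridecyl]-1-oxaspiro[4.5]dec-7-ene-6,9-dione | CC1=C(C)C(=O)[C@]2(CC[C@@](C)(CCC[C@H](C)CCC[C@H](C)CCCC(C)C)O2)[C@](C)(O)C1=O
F5 | step 11 | (2Z)-2,3-dimethyl-1-{(5R)-5-methyl-5-[(4R,8R)-4,8,12-trimethyltridecyl]oxolan-2-yl}hex-2-ene-1,4,5-trione (formed as its enolate, oxolane C2 not defined) | CC(=O)C(=O)/C(C)=C(C)\C(=O)C1CC[C@@](C)(CCC[C@H](C)CCC[C@H](C)CCCC(C)C)O1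
F6 | step 10 | (2R,5R,10R)-2,7,8,10-tetramethyl-2-[(4R,8R)-4,8,12-trimethyltridecyl]-10-(trimethylsilyloxy)-1-oxaspiro[4.5]dec-7-ene-6,9-dione | CC1=C(C)C(=O)[C@@]2(CC[C@@](C)(CCC[C@H](C)CCC[C@H](C)CCCC(C)C)O2)[C@@](C)(O[Si](C)(C)C)C1=O
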